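**Retrosynthetic overview**
1. Labels: ring A is the gem-dimethyl dienone and ring C the methoxy arene. Ring B is the central arene with B1 (CH2 to ring A), B2 (OH), B3 (CH2 to ring C), B4 (OH), B5 (butyryl) and B6 (OH).
2. Feature that carries the plan: B6-B1-B2-B3 has the oxidation pattern of an acetoacetate (ester C, alpha C, ketone C, gamma C), and the two methylene bridges sit on its alpha and gamma carbons. B4-B5 is an oxygen-bearing carbon next to an acyl-bearing carbon, that is, an alkoxy ynone.
3. Last disconnections: global O-debenzylation. Ring B is then opened at B3-B4 and B5-B6 to a 2,4-dialkylated 1-methoxy-1,3-bis(silyloxy)diene and 1-benzyloxyhex-1-yn-3-one ([4+2] addition, then loss of methanol).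
4. The diene goes back to methyl acetoacetate. It is alkylated at the gamma carbon by a ring C benzylic bromide and then at the alpha carbon by a ring A bromomethyl bis(benzyl enol ether). The A-B-C connectivity is therefore settled on an open chain and never depends on the site selectivity of an arene.
5. Ring order: the carbocycles of ring C (2-methylphloroglucinol) and ring A (phloroglucinol, dearomatised by gem-dimethylation) are bought and decorated first. Ring B is the only ring that is built, and it is closed last.

Key step: step 21

Assumption: the second O-benzylation of butyrylfilicinic acid is taken to fall on the ring oxygen next to the free ring CH (2,4-dienone form, as ring A is drawn in the target); any other O-regioisomer, and any E/Z mixture in the silyl enol ethers, converges on the same target.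

Step 1
Reactants: 1 phloroglucinol; 2 butanoyl chloride
Product: 3 1-(2,4,6-trihydroxyphenyl)butan-1-one
Conditions: AlCl3 (3 equiv), CH2Cl2/PhNO2, 0 to 40 °C; then 1 M HCl
Reagents that add atoms: none
Why: Friedel-Crafts C-acylation of the symmetrical, very electron-rich triol should stop at the monoketone because the first acyl group, held by hydrogen bonds, deactivates the ring.

Step 2
Reactants: 3 1-(2,4,6-trihydroxyphenyl)butan-1-one
Product: 4 2-butanoyl-3,5-dihydroxy-6,6-dimethylcyclohexa-2,4-dien-1-one (butyrylfilicinic acid)
Conditions: MeI (2.2 equiv), NaOMe (3 equiv), MeOH, 0 °C to rt; then 1 M HCl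
Reagents that add atoms: iodomethane, CI
Why: Dearomatising double C-methylation of the acylphloroglucinol polyanion, the established entry to acylfilicinic acids, should place both methyl groups on one ring carbon because the monomethylated carbon is the most nucleophilic site of the anion, and over-methylated material is removed by chromatography.

Step 3
Reactants: 4 butyrylfilicinic acid
Product: 5 3,5-bis(benzyloxy)-2-butanoyl-6,6-dimethylcyclohexa-2,4-dien-1-one
Conditions: BnOH (2.4 equiv), PPh3, diisopropyl azodicarboxylate (DIAD), THF, 0 °C to rt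
Reagents that add atoms: benzyl alcohol, OCc1ccccc1
Why: Mitsunobu etherification, which goes to oxygen with cyclic enolised 1,3-dicarbonyl compounds, should cap both acidic enol OH groups under neutral conditions and avoid the C-benzylation of the free ring CH that benzyl bromide and base would cause.

Step 4
Reactants: 5 ring A bis(benzyl enol ether)
Product: 6 3,5-bis(benzyloxy)-2-butanoyl-4-iodo-6,6-dimethylcyclohexa-2,4-dien-1-one
Conditions: NIS (1.1 equiv), MeCN, 0 °C to rt, dark
Reagents that add atoms: N-iodosuccinimide, O=C1CCC(=O)N1I
Why: Electrophilic iodination (attack of the iodonium source on the enol ether carbon C4, then loss of the proton) should hit the only ring CH, as in the alpha-iodination of vinylogous esters.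

Step 5
Reactants: 6 ring A iodide
Product: 7 3,5-bis(benzyloxy)-2-butanoyl-4-(hydroxymethyl)-6,6-dimethylcyclohexa-2,4-dien-1-one
Conditions: Bu3SnCH2OH (1.3 equiv), Pd(PPh3)4 (5 mol %), 1,4-dioxane, 85 °C
Reagents that add atoms: (tributylstannyl)methanol, CCCC[Sn](CCCC)(CCCC)CO
Why: Stille cross-coupling of the alkenyl iodide under zerovalent palladium catalysis should transfer the hydroxymethyl group in preference to butyl and tolerates both ketones and the enol ethers.

Step 6
Reactants: 7 ring A allylic alcohol
Product: 8 3,5-bis(benzyloxy)-4-(bromomethyl)-2-butanoyl-6,6-dimethylcyclohexa-2,4-dien-1-one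
Conditions: CBr4, PPh3, CH2Cl2, -10 °C; used crude
Reagents that add atoms: tetrabromomethane, BrC(Br)(Br)Br
Why: Appel bromination converts the primary allylic alcohol to the bromide under neutral conditions that spare the acid-labile enol ethers, and the bromide is used at once because the neighbouring benzyloxy group makes it ionise easily.

Step 7
Reactants: 9 2-methylbenzene-1,3,5-triol; 2 butanoyl chloride
Product: 10 1-(2,4,6-trihydroxy-3-methylphenyl)butan-1-one
Conditions: AlCl3 (3 equiv), CH2Cl2/PhNO2, 0 to 40 °C; then 1 M HCl
Reagents that add atoms: none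
Why: Friedel-Crafts acylation at one of the two equivalent free positions of the C-methyl triol, with the same self-limiting monoacylation as in step 1.

Step 8
Reactants: 10 1-(2,4,6-trihydroxy-3-methylphenyl)butan-1-one
Product: 11 1-[4,6-bis(benzyloxy)-2-hydroxy-3-methylphenyl]butan-1-one
Conditions: BnBr (2.05 equiv), K2CO3, acetone, reflux
Reagents that add atoms: benzyl bromide, BrCc1ccccc1
Why: Williamson benzylation with two equivalents should take the free para OH first and then the less hindered ortho OH, while the OH wedged between methyl and butyryl stays behind as the hydrogen-bonded chelate, the usual selectivity of C-methylated phloracylophenones.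

Step 9
Reactants: 11 1-[4,6-bis(benzyloxy)-2-hydroxy-3-methylphenyl]butan-1-one
Product: 12 1-[4,6-bis(benzyloxy)-2-methoxy-3-methylphenyl]butan-1-one
Conditions: MeI (3 equiv), K2CO3, DMF, 40 °C
Reagents that add atoms: iodomethane, CI
Why: Williamson methylation of the last, chelated phenol places the methyl ether between the methyl and butyryl groups, and K2CO3 is too weak a base to enolise the ketone.

Step 10
Reactants: 12 1-[4,6-bis(benzyloxy)-2-methoxy-3-methylphenyl]butan-1-one
Product: 14 2,6-bis(benzyloxy)-3-butanoyl-4-methoxy-5-methylbenzaldehyde, via aryl iminium salt 13 (not isolated)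
Conditions: POCl3 (1.5 equiv), DMF, 0 to 45 °C; then ice/H2O
Reagents that add atoms: N,N-dimethylformamide, CN(C)C=O; water, O
Why: Vilsmeier-Haack formylation can strike only the single free ring position, which is ortho to both benzyloxy groups and para to the methoxy group, and the ketone deactivates little because its two ortho substituents twist it out of conjugation.

Step 11
Reactants: 14 ring C aldehyde
Product: 15 1-[2,4-bis(benzyloxy)-3-(hydroxymethyl)-6-methoxy-5-methylphenyl]butan-1-one
Conditions: NaBH4, THF/MeOH, -20 °C
Reagents that add atoms: none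
Why: Chemoselective borohydride reduction, in which the aldehyde is reduced far faster at low temperature than the doubly ortho-substituted aryl propyl ketone.

Step 12
Reactants: 15 ring C benzylic alcohol
Product: 16 1-[2,4-bis(benzyloxy)-3-(bromomethyl)-6-methoxy-5-methylphenyl]butan-1-one
Conditions: CBr4, PPh3, CH2Cl2, 0 °C
Reagents that add atoms: tetrabromomethane, BrC(Br)(Br)Br
Why: Appel bromination under neutral conditions gives a benzylic bromide that is strongly activated by three alkoxy groups but cannot condense with itself by Friedel-Crafts alkylation because its ring is hexasubstituted.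

Step 13
Reactants: 17 methyl acetoacetate
Product: 19 1-methoxy-1,3-bis(trimethylsilyloxy)buta-1,3-diene, via methyl 3-(trimethylsilyloxy)but-2-enoate 18 (not isolated)
Conditions: Me3SiOTf (2.1 equiv), Et3N (2.3 equiv), Et2O, 0 °C to rt
Reagents that add atoms: trimethylsilyl trifluoromethanesulfonate, C[Si](C)(C)OS(=O)(=O)C(F)(F)F
Why: Double soft enolisation (O-silylation by the silyl triflate, deprotonation by the amine) is a known one-flask preparation of this parent bis(silyloxy)diene.

Step 14
Reactants: 16 ring C benzylic bromide; 19 parent bis(silyloxy)diene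
Product: 21 methyl 5-[2,6-bis(benzyloxy)-3-butanoyl-4-methoxy-5-methylphenyl]-3-oxopentanoate, via silyl enol ether adduct 20 (not isolated)
Conditions: 19 (1.5 equiv), ZnBr2 (10 mol %), CH2Cl2, -40 to 0 °C; then 1 M HCl, THF, 0 °C
Reagents that add atoms: none
Why: Lewis acid promoted SN1-type alkylation of a silyl dienol ether (vinylogous Mukaiyama-type alkylation), in which ZnBr2 ionises the trialkoxybenzyl bromide and the diene answers through its gamma terminus, gives the C4-benzylated acetoacetate without exposing the aryl ketone to the strongly basic acetoacetate dianion.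

Step 15
Reactants: 21 gamma-alkylated keto ester; 8 ring A bromide
Product: 23 methyl 5-[2,6-bis(benzyloxy)-3-butanoyl-4-methoxy-5-methylphenyl]-2-{[2,6-bis(benzyloxy)-5-butanoyl-3,3-dimethyl-4-oxocyclohexa-1,5-dien-1-yl]methyl}-3-oxopentanoate (racemic), via sodium enolate 22 (not isolated)
Conditions: NaH (0.95 equiv), THF, 0 °C; then 8, 0 °C to rt
Reagents that add atoms: none
Why: Acetoacetic ester alkylation, in which the soft sodium enolate should displace the reactive allylic bromide through carbon (SN2), a slight deficit of base keeps the less acidic product protonated so that its enolate oxygen does not attack the ring A vinylogous ester, and the new stereocentre at B1 forms as a racemate that is erased in step 16.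

Step 16
Reactants: 23 doubly alkylated keto ester
Product: 24 methyl 3-(trimethylsilyloxy)pent-2-enoate carrying both arms (E/Z mixture)
Conditions: Me3SiCl (1.5 equiv), Et3N (1.6 equiv), toluene, rt
Reagents that add atoms: chlorotrimethylsilane, C[Si](C)(C)Cl
Why: O-silylation of the keto ester enol with Me3SiCl and Et3N gives the conjugated silyloxy enoate and leaves the two simple ketones untouched, the standard first stage in the preparation of substituted bis(silyloxy)dienes.

Step 17
Reactants: 24 silyloxy enoate
Product: 25 (1Z,3Z)-1-methoxy-1,3-bis(trimethylsilyloxy)diene with the ring A arm on B1 and the ring C arm on B3 and both spectator butyryl groups as trimethylsilyl enol ethers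
Conditions: Me3SiCl (6 equiv), THF, -78 °C, then LiN(iPr)2 (3.5 equiv) added slowly, -78 to 0 °C; pentane, filtration under argon; used crude
Reagents that add atoms: chlorotrimethylsilane, C[Si](C)(C)Cl
Why: Kinetic deprotonation with the silyl chloride already present (in situ trapping of lithium enolates) completes the ketene acetal, and since LiN(iPr)2 cannot tell the gamma CH2 of the silyloxy enoate from the alpha CH2 groups of the two butyryl ketones all three sites are deliberately enolised and silylated, which also hides both ketones from TiCl4 and lowers the electrophilicity of ring A, while the Z geometry at B2=B3 follows from deprotonation in the conformer that turns the ring C arm away from the B1 substituent.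

Step 18
Reactants: 2 butanoyl chloride
Product: 26 N-methoxy-N-methylbutanamide
Conditions: MeNH(OMe)·HCl, Et3N (2.2 equiv), CH2Cl2, 0 °C to rt
Reagents that add atoms: N,O-dimethylhydroxylamine hydrochloride, CNOC.Cl
Why: Simple N-acylation of the hydroxylamine gives the amide needed for a clean single acylation of the acetylide in a Weinreb ketone synthesis.

Step 19
Reactants: 27 trichloroethylene
Product: 29 benzyl (E)-1,2-dichlorovinyl ether, via dichloroacetylene 28 (not isolated)
Conditions: BnOH, KH (1.2 equiv), THF, 0 °C; then 27, -50 °C to rt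
Reagents that add atoms: benzyl alcohol, OCc1ccccc1
Why: Base-induced loss of HCl from trichloroethylene followed by anti addition of benzyloxide to the haloalkyne is the established route to (E)-1,2-dichlorovinyl ethers.

Step 20
Reactants: 29 benzyl (E)-1,2-dichlorovinyl ether; 26 N-methoxy-N-methylbutanamide
Product: 33 1-benzyloxyhex-1-yn-3-one, via benzyl chloroethynyl ether 30 (not isolated), via lithium benzyloxyacetylide 31 (not isolated), via lithium hemiaminal alkoxide 32 (not isolated)
Conditions: n-BuLi (2.2 equiv), THF, -78 °C; then 26, -78 to -20 °C; cold H2O; kept below 0 °C and used at once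
Reagents that add atoms: none
Why: Elimination of LiCl and chlorine-lithium exchange give the alkoxyacetylide, whose addition to the N-methoxy-N-methylamide stops at the chelated tetrahedral adduct (Weinreb ketone synthesis), so that no tertiary alcohol forms and the ynone appears only on the cold quench.

Step 21
Reactants: 25 tetrasilylated diene; 33 1-benzyloxyhex-1-yn-3-one
Product: 36 pentabenzyl ether of the target (B2-OH and B6-OH free), via cyclohexa-1,4-diene cycloadduct 34 (not isolated), via tetrasilylated arene 35 (not isolated)
Conditions: 33 (1.0 equiv), TiCl4 (1.1 equiv, added last), CH2Cl2, -78 to -30 °C; cold H2O; then aq citric acid, THF, 0 °C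
Reagents that add atoms: none
Why: Proposed new method: TiCl4 binds the ynone carbonyl and makes the benzyloxy-bearing carbon B4 strongly electrophilic, the gamma terminus B3 of the diene (pushed by three oxygen donors) bonds to it, and the titanium allenolate carbon B5 then closes on the O-silylated ester carbon B6, either in one asynchronous [4+2] event or as a Mukaiyama-Michael addition followed by a 6-exo-trig closure of ring B. Cycloadduct 34 carries H on B3 and OMe on B6 in a 1,4 relation, so it loses methanol to give arene 35, and mild acid then strips the two aryl silyl ethers and returns the two spectator enol ethers to butyryl groups. The closest known reaction type is the cycloaromatisation of 1-alkoxy-1,3-bis(silyloxy)buta-1,3-dienes with acetylenic ketones and esters to resorcinols, whereas a beta-alkoxy ynone as the two-carbon partner and a 2,4-dialkylated diene of this size have not been shown. No stereocentre survives, since B3 and B6 of 34 form as a mixture and both become sp2. The step needs one orientation, secured by the match of the most nucleophilic terminus B3 with the only electrophilic alkyne carbon B4, and it needs the ketene acetal diene to react ahead of the two simple enol silyl ethers, secured by its much higher nucleophilicity and by one equivalent of ynone, while the alkyl group on B1 shuts off the [3+3] mode through B1 and the ketone carbonyl because that path could not aromatise. The 3Z geometry keeps the ring C arm on the outside of the s-cis diene, and the mixture stays at or below -30 °C because benzyl ynol ethers rearrange or lose benzyl on warming.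

Step 22
Reactants: 36 pentabenzyl ether
Product: 37 Filixsaure (target)
Conditions: H2 (1 atm), Pd/C (10% Pd on carbon), EtOAc/MeOH, rt
Reagents that add atoms: none
Why: Catalytic hydrogenolysis cleaves the three aryl benzyl ethers and the two benzyl enol ethers under neutral conditions, which avoids the acid- or base-induced scrambling of methylene bridges typical of this family, and the hydrogen-bonded ketones and tetrasubstituted enol double bonds should not be reduced at one atmosphere.

**Compound list**
1 | phloroglucinol (benzene-1,3,5-triol) | Oc1cc(O)cc(O)c1 | starting material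
2 | butanoyl chloride (butyryl chloride) | CCCC(=O)Cl | starting material
3 | 1-(2,4,6-trihydroxyphenyl)butan-1-one | CCCC(=O)c1c(O)cc(O)cc1O | intermediate
4 | 2-butanoyl-3,5-dihydroxy-6,6-dimethylcyclohexa-2,4-dien-1-one (butyrylfilicinic acid) | CCCC(=O)C1=C(O)C=C(O)C(C)(C)C1=O | intermediate
5 | 3,5-bis(benzyloxy)-2-butanoyl-6,6-dimethylcyclohexa-2,4-dien-1-one | CCCC(=O)C1=C(OCc2ccccc2)C=C(OCc2ccccc2)C(C)(C)C1=O | intermediate
6 | 3,5-bis(benzyloxy)-2-butanoyl-4-iodo-6,6-dimethylcyclohexa-2,4-dien-1-one | CCCC(=O)C1=C(OCc2ccccc2)C(I)=C(OCc2ccccc2)C(C)(C)C1=O | intermediate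
7 | 3,5-bis(benzyloxy)-2-butanoyl-4-(hydroxymethyl)-6,6-dimethylcyclohexa-2,4-dien-1-one | CCCC(=O)C1=C(OCc2ccccc2)C(CO)=C(OCc2ccccc2)C(C)(C)C1=O | intermediate
8 | 3,5-bis(benzyloxy)-4-(bromomethyl)-2-butanoyl-6,6-dimethylcyclohexa-2,4-dien-1-one | CCCC(=O)C1=C(OCc2ccccc2)C(CBr)=C(OCc2ccccc2)C(C)(C)C1=O | intermediate
9 | 2-methylbenzene-1,3,5-triol (2-methylphloroglucinol) | Cc1c(O)cc(O)cc1O | starting material
10 | 1-(2,4,6-trihydroxy-3-methylphenyl)butan-1-one | CCCC(=O)c1c(O)cc(O)c(C)c1O | intermediate
11 | 1-[4,6-bis(benzyloxy)-2-hydroxy-3-methylphenyl]butan-1-one | CCCC(=O)c1c(O)c(C)c(OCc2ccccc2)cc1OCc1ccccc1 | intermediate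
12 | 1-[4,6-bis(benzyloxy)-2-methoxy-3-methylphenyl]butan-1-one | CCCC(=O)c1c(OC)c(C)c(OCc2ccccc2)cc1OCc1ccccc1 | intermediate
13 | [2,6-bis(benzyloxy)-3-butanoyl-4-methoxy-5-methylphenyl]methylidene(dimethyl)ammonium dichlorophosphate (not isolated) | CCCC(=O)c1c(OC)c(C)c(OCc2ccccc2)c(C=[N+](C)C)c1OCc1ccccc1.[O-]P(=O)(Cl)Cl | intermediate
14 | 2,6-bis(benzyloxy)-3-butanoyl-4-methoxy-5-methylbenzaldehyde | CCCC(=O)c1c(OC)c(C)c(OCc2ccccc2)c(C=O)c1OCc1ccccc1 | intermediate
15 | 1-[2,4-bis(benzyloxy)-3-(hydroxymethyl)-6-methoxy-5-methylphenyl]butan-1-one | CCCC(=O)c1c(OC)c(C)c(OCc2ccccc2)c(CO)c1OCc1ccccc1 | intermediate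
16 | 1-[2,4-bis(benzyloxy)-3-(bromomethyl)-6-methoxy-5-methylphenyl]butan-1-one | CCCC(=O)c1c(OC)c(C)c(OCc2ccccc2)c(CBr)c1OCc1ccccc1 | intermediate
17 | methyl acetoacetate | CC(=O)CC(=O)OC | starting material
18 | methyl 3-(trimethylsilyloxy)but-2-enoate (not isolated) | CC(O[Si](C)(C)C)=CC(=O)OC | intermediate
19 | 1-methoxy-1,3-bis(trimethylsilyloxy)buta-1,3-diene | C=C(O[Si](C)(C)C)C=C(OC)O[Si](C)(C)C | intermediate
20 | methyl 5-[2,6-bis(benzyloxy)-3-butanoyl-4-methoxy-5-methylphenyl]-3-(trimethylsilyloxy)pent-2-enoate (not isolated) | CCCC(=O)c1c(OC)c(C)c(OCc2ccccc2)c(CCC(O[Si](C)(C)C)=CC(=O)OC)c1OCc1ccccc1 | intermediate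
21 | methyl 5-[2,6-bis(benzyloxy)-3-butanoyl-4-methoxy-5-methylphenyl]-3-oxopentanoate | CCCC(=O)c1c(OC)c(C)c(OCc2ccccc2)c(CCC(=O)CC(=O)OC)c1OCc1ccccc1 | intermediate
22 | sodium enolate of 21 (not isolated) | CCCC(=O)c1c(OC)c(C)c(OCc2ccccc2)c(CCC([O-])=CC(=O)OC)c1OCc1ccccc1.[Na+] | intermediate
23 | methyl 5-[2,6-bis(benzyloxy)-3-butanoyl-4-methoxy-5-methylphenyl]-2-{[2,6-bis(benzyloxy)-5-butanoyl-3,3-dimethyl-4-oxocyclohexa-1,5-dien-1-yl]methyl}-3-oxopentanoate (racemic at C2) | CCCC(=O)c1c(OC)c(C)c(OCc2ccccc2)c(CCC(=O)C(CC2=C(OCc3ccccc3)C(C)(C)C(=O)C(C(=O)CCC)=C2OCc2ccccc2)C(=O)OC)c1OCc1ccccc1 | intermediate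
24 | 3-O-trimethylsilyl enol ether of 23 (conjugated pent-2-enoate, E/Z mixture) | CCCC(=O)c1c(OC)c(C)c(OCc2ccccc2)c(CCC(O[Si](C)(C)C)=C(CC2=C(OCc3ccccc3)C(C)(C)C(=O)C(C(=O)CCC)=C2OCc2ccccc2)C(=O)OC)c1OCc1ccccc1 | intermediate
25 | key diene: (1Z,3Z)-1-methoxy-1,3-bis(trimethylsilyloxy)penta-1,3-diene with the CH2 arm to the ring A bis(benzyl enol ether) on C2 (B1) and the ring C aryl group on C5; both spectator butyryl groups as (Z)-1-(trimethylsilyloxy)but-1-enyl groups | CC/C=C(\O[Si](C)(C)C)c1c(OC)c(C)c(OCc2ccccc2)c(C/C=C(\O[Si](C)(C)C)/C(CC2=C(OCc3ccccc3)C(C)(C)C(=O)C(/C(O[Si](C)(C)C)=C/CC)=C2OCc2ccccc2)=C(/OC)O[Si](C)(C)C)c1OCc1ccccc1 | intermediate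
26 | N-methoxy-N-methylbutanamide | CCCC(=O)N(C)OC | intermediate
27 | trichloroethylene | ClC=C(Cl)Cl | starting material
28 | dichloroacetylene (not isolated) | ClC#CCl | intermediate
29 | benzyl (E)-1,2-dichlorovinyl ether | Cl/C=C(/Cl)OCc1ccccc1 | intermediate
30 | benzyl chloroethynyl ether (not isolated) | ClC#COCc1ccccc1 | intermediate
31 | lithium benzyloxyacetylide (not isolated) | [Li]C#COCc1ccccc1 | intermediate
32 | lithium 1-benzyloxy-3-[methoxy(methyl)amino]hex-1-yn-3-olate (racemic, not isolated) | CCCC([O-])(C#COCc1ccccc1)N(C)OC.[Li+] | intermediate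
33 | 1-benzyloxyhex-1-yn-3-one | CCCC(=O)C#COCc1ccccc1 | intermediate
34 | cyclohexa-1,4-diene cycloadduct: B6 (OMe, OSiMe3), B1=B2 (OSiMe3 on B2), B3 (H, CH2 to ring C), B4 (OBn)=B5 (butyryl); mixture of diastereomers, not isolated | COC1(O[Si](C)(C)C)C(CC2=C(OCc3ccccc3)C(C)(C)C(=O)C(/C(O[Si](C)(C)C)=C/CC)=C2OCc2ccccc2)=C(O[Si](C)(C)C)C(Cc2c(OCc3ccccc3)c(C)c(OC)c(/C(O[Si](C)(C)C)=C/CC)c2OCc2ccccc2)C(OCc2ccccc2)=C1C(=O)CCC | intermediate
35 | tetrasilylated arene: ring B aromatic with OSiMe3 on B2 and B6, OBn on B4, both spectator enol silyl ethers intact (not isolated) | CCCC(=O)c1c(O[Si](C)(C)C)c(CC2=C(OCc3ccccc3)C(C)(C)C(=O)C(/C(O[Si](C)(C)C)=C/CC)=C2OCc2ccccc2)c(O[Si](C)(C)C)c(Cc2c(OCc3ccccc3)c(C)c(OC)c(/C(O[Si](C)(C)C)=C/CC)c2OCc2ccccc2)c1OCc1ccccc1 | intermediate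
36 | pentabenzyl ether of the target (benzyl on both ring A enol oxygens, on B4-O and on both ring C phenol oxygens) | CCCC(=O)C1=C(OCc4ccccc4)C(Cc2c(O)c(Cc3c(OCc4ccccc4)c(C)c(OC)c(C(=O)CCC)c3OCc4ccccc4)c(OCc4ccccc4)c(C(=O)CCC)c2O)=C(OCc4ccccc4)C(C)(C)C1=O | intermediate
37 | Filixsaure | CCCC(=O)C1=C(O)C(Cc2c(O)c(Cc3c(O)c(C)c(OC)c(C(=O)CCC)c3O)c(O)c(C(=O)CCC)c2O)=C(O)C(C)(C)C1=O | target

**Totals**
- Total step count: 22.
- Longest linear sequence: 12 steps (steps 7 to 12, 14 to 17, 21 and 22).

**Steps most likely to fail**

**1. Step 21 (carries the label).**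
What may go wrong:
- dealkylation of the titanium-bound ynol ether by chloride, or its sigmatropic rearrangement, before the C-C bond forms;
- a halt after the first bond without closure onto B6;
- intramolecular attack of the B3 terminus on the ring A vinylogous ester;
- capture of TiCl4 by the ring A carbonyl;
- reaction of the spectator enol silyl ethers;
- protodesilylation of the diene.

The fallback gives up the cycloaddition. It uses the known Mannich base/quinone methide coupling by which methylene-bridged acylphloroglucinols are assembled. It sets out from 3, 4 and 12 and comes back to the route at 37. Hydrogenolysis of 12 (H2, Pd/C) gives 1-(4,6-dihydroxy-2-methoxy-3-methylphenyl)butan-1-one F1. Aminomethylation of 4 with dimethyl(methylidene)ammonium iodide gives 2-butanoyl-4-[(dimethylamino)methyl]-3,5-dihydroxy-6,6-dimethylcyclohexa-2,4-dien-1-one F2. On warming with an excess of 3, F2 loses dimethylamine and alkylates one of the two equivalent free positions of 3. This gives 2-butanoyl-4-[(3-butanoyl-2,4,6-trihydroxyphenyl)methyl]-3,5-dihydroxy-6,6-dimethylcyclohexa-2,4-dien-1-one F3. Compound F1 is aminomethylated in the same way at its only free position to 1-{3-[(dimethylamino)methyl]-2,4-dihydroxy-6-methoxy-5-methylphenyl}butan-1-one F4. Warming F4 with F3, whose only free ring carbon is B3, should give 37. Short reaction times and the absence of strong base are needed to hold back exchange of the methylene bridges.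

**2. Step 17.**
What may go wrong:
- incomplete or uneven enolisation of the three carbonyl units;
- attack of the amide base or of a lithium enolate on the ring A vinylogous ester with loss of benzyl alcohol;
- hydrolysis of the ketene acetal during isolation.

The fallback replaces hard, anionic enolisation by soft enolisation. It sets out from 23, skips 24 and comes back at 25. Me3SiOTf (4.5 equiv) and Et3N (5 equiv) in Et2O at 0 °C put on all four silyl groups in one operation, through O-silylated oxocarbenium ions that a tertiary amine deprotonates. No free enolate and no amide base is ever present next to ring A. This is the method of step 13 applied to the full substrate, and it makes no new compound.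

**3. Step 3.**
What may go wrong:
- C-benzylation at the free ring CH;
- etherification at the side-chain oxygen or at the hindered oxygen next to the gem-dimethyl carbon;
- incomplete reaction of the hydrogen-bonded enol.

The fallback reverses the polarity of the C-O bond formation, so that C-alkylation is excluded by construction. It sets out from 4 and comes back at 5. Oxalyl chloride with a trace of DMF in CH2Cl2 turns both enol OH groups into vinylogous acid chlorides and gives 2-butanoyl-3,5-dichloro-6,6-dimethylcyclohexa-2,4-dien-1-one F5. Two equivalents of BnONa (from BnOH and NaH, THF, 0 °C) then replace both chlorides by addition-elimination to give 5.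

**Further compounds**
F1 | step 21 | 1-(4,6-dihydroxy-2-methoxy-3-methylphenyl)butan-1-one | CCCC(=O)c1c(OC)c(C)c(O)cc1O
F2 | step 21 | 2-butanoyl-4-[(dimethylamino)methyl]-3,5-dihydroxy-6,6-dimethylcyclohexa-2,4-dien-1-one | CCCC(=O)C1=C(O)C(CN(C)C)=C(O)C(C)(C)C1=O
F3 | step 21 | 2-butanoyl-4-[(3-butanoyl-2,4,6-trihydroxyphenyl)methyl]-3,5-dihydroxy-6,6-dimethylcyclohexa-2,4-dien-1-one | CCCC(=O)C1=C(O)C(Cc2c(O)cc(O)c(C(=O)CCC)c2O)=C(O)C(C)(C)C1=O
F4 | step 21 | 1-{3-[(dimethylamino)methyl]-2,4-dihydroxy-6-methoxy-5-methylphenyl}butan-1-one | CCCC(=O)c1c(OC)c(C)c(O)c(CN(C)C)c1O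
F0 | step 17 | none | none
F5 | step 3 | 2-butanoyl-3,5-dichloro-6,6-dimethylcyclohexa-2,4-dien-1-one | CCCC(=O)C1=C(Cl)C=C(Cl)C(C)(C)C1=O
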